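**Plan**

1. Numbering follows the flavanones: unit 1 is benzo ring A, pyranone ring C and aryl ring B (O1–C8a, C1'–C6'); unit 2 is benzo ring D, pyranone ring F and syringyl ring E (O1''–C8a'', C1'''–C6'''); the units meet at C2'–C8''. The enabling feature is ring D, an acylphloroglucinol (oxygen on C5'', C7'', C8a''; acyl on C4a'') that is the Claisen fold of the cinnamoyl chain C8a''→C2''; its aryl-bearing C8'' can begin as the benzylic carbon of a ring B arylacetate held in a 3-aryl-4-methoxy-2-pyrone.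
2. Retrosynthetic cuts, in order: the three benzyl ethers; O1–C2 and C2–C3 (ring C); O1''–C2'' (ring F); C4a''–C8a'' (ring D, reopened to the pyrone); C4a''–C4''; C6''–C5'' and C8''–C7'' (pyrone carbons); and the biaryl bond C2'–C8'', made as an aryl–CH2 bond.
3. Forward order: ring B bromide → arylacetate → 2-pyrone (temporary ring) → cinnamoylmethyl pyrone → ring D by unfolding and Claisen folding → ring F → ring B aldehyde → ring C with ring A attached → debenzylation.
4. Stereochemistry: C2'' (S) comes from a cinchona-thiourea-catalysed oxa-Michael closure of the ring D 2'-hydroxychalcone; C2 (S) comes from the same catalyst acting on an alkylidene β-keto ester, followed by acidic decarboxylation. No strong base touches the molecule after either centre exists.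
5. Ring F is closed while ring B still carries its acetal, because a free C8a'' hydroxyl would otherwise form a lactol with the aldehyde or add 6-exo to the unit 1 enone.

Key step: step 9

Assumption 1: the target as drawn fixes only C2 and C2'' (both S); the configuration about the hindered C2'–C8'' axis is not specified, so the route controls the two carbon centres and carries whatever rotamer mixture forms.
Assumption 2: catalyst Q (the 3,5-bis(trifluoromethyl)phenyl thiourea of 9-amino(9-deoxy)epi-quinidine) is taken to give the (2S) sense in both closures; if a model cyclisation of (E)-1-[2-(benzyloxy)-6-hydroxy-4-methoxyphenyl]-3-phenylprop-2-en-1-one shows the opposite sense, its quinine-derived pseudoenantiomer is used under the same conditions.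

**Route**

Step 1
Reactants: 1 2-bromo-3,4-dimethoxybenzaldehyde
Product: 2 2-(2-bromo-3,4-dimethoxyphenyl)-1,3-dioxolane
Conditions: ethylene glycol (3 equiv), TsOH·H2O (2 mol %), toluene, reflux, Dean–Stark
Reagents that add atoms: ethylene glycol, OCCO
Why: Acid-catalysed acetalisation with azeotropic removal of water masks the aldehyde as a base-stable 1,3-dioxolane that should survive the organozinc, amide-base and methoxide steps ahead.

Step 2
Reactants: 2 2-(2-bromo-3,4-dimethoxyphenyl)-1,3-dioxolane; 3 ethyl bromoacetate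
Product: 5 ethyl 2-[6-(1,3-dioxolan-2-yl)-2,3-dimethoxyphenyl]acetate, via Reformatsky reagent (2-ethoxy-2-oxoethyl)zinc bromide 4 (not isolated)
Conditions: 3, Zn dust (TMSCl-activated), THF, 40 °C; then 2, Pd(dba)2 (2 mol %), Q-Phos [(C5Ph5)Fe(C5H4P(t-Bu)2)] (2 mol %), THF, 25 → 60 °C
Reagents that add atoms: none
Why: Negishi-type palladium-catalysed α-arylation of a Reformatsky reagent tolerates ortho-substituted aryl bromides when a bulky electron-rich monophosphine is used, and it forms the future biaryl bond C2'–C8'' as an unhindered aryl–CH2 bond.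

Step 3
Reactants: 5 ethyl 2-[6-(1,3-dioxolan-2-yl)-2,3-dimethoxyphenyl]acetate
Product: 6 ethyl 2-[6-(1,3-dioxolan-2-yl)-2,3-dimethoxyphenyl]-3-oxobutanoate
Conditions: LiN(iPr)2 (1.1 equiv), THF, −78 °C; N-methoxy-N-methylacetamide (1.2 equiv), −78 → 0 °C; AcOH quench
Reagents that add atoms: N-methoxy-N-methylacetamide, CC(=O)N(C)OC
Why: Crossed Claisen acylation of the lithium ester enolate by an N-methoxy-N-methylamide stops at the chelated tetrahedral adduct, so one equivalent of base is enough and double acylation is avoided while the C8''–C7'' bond is made.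

Step 4
Reactants: 6 ethyl 2-[6-(1,3-dioxolan-2-yl)-2,3-dimethoxyphenyl]-3-oxobutanoate
Product: 8 3-[6-(1,3-dioxolan-2-yl)-2,3-dimethoxyphenyl]-4-hydroxy-6-methyl-2H-pyran-2-one, via 3,5-dioxohexanoate ester 7 (not isolated)
Conditions: LiN(iPr)2 (2.2 equiv), THF, −78 → 0 °C; N-methoxy-N-methylacetamide (1.1 equiv), −78 → 0 °C; AcOH quench; then DBU (1.2 equiv), toluene, 80 °C; pH 4–5 citrate work-up, 0 °C
Reagents that add atoms: N-methoxy-N-methylacetamide, CC(=O)N(C)OC
Why: The β-keto ester dianion is acylated at its terminal γ-carbon (dianion Claisen acylation, forming C6''–C5''), and the resulting 3,5-dioxo ester undergoes base-promoted enol lactonisation to the 4-hydroxy-2-pyrone, the standard entry to triacetic-lactone-type rings.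

Step 5
Reactants: 8 3-[6-(1,3-dioxolan-2-yl)-2,3-dimethoxyphenyl]-4-hydroxy-6-methyl-2H-pyran-2-one
Product: 9 3-[6-(1,3-dioxolan-2-yl)-2,3-dimethoxyphenyl]-4-methoxy-6-methyl-2H-pyran-2-one
Conditions: Me2SO4 (1.2 equiv), K2CO3, acetone, reflux
Reagents that add atoms: dimethyl sulfate, COS(=O)(=O)OC
Why: Williamson-type O-methylation of the acidic 4-hydroxy-2-pyrone with a hard methylating agent and carbonate gives the 4-methoxy-2-pyrone, as with triacetic acid lactone itself, and fixes the C7'' methyl ether before ring D exists.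

Step 6
Reactants: 10 syringaldehyde (4-hydroxy-3,5-dimethoxybenzaldehyde)
Product: 11 4-(benzyloxy)-3,5-dimethoxybenzaldehyde
Conditions: BnBr (1.2 equiv), K2CO3, DMF, 60 °C
Reagents that add atoms: benzyl bromide, BrCc1ccccc1
Why: Williamson ether synthesis on the acidic para-formyl phenol proceeds readily in a dipolar solvent despite the two flanking methoxy groups.

Step 7
Reactants: 11 4-(benzyloxy)-3,5-dimethoxybenzaldehyde; 12 diethyl {2-[methoxy(methyl)amino]-2-oxoethyl}phosphonate
Product: 13 (2E)-3-[4-(benzyloxy)-3,5-dimethoxyphenyl]-N-methoxy-N-methylprop-2-enamide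
Conditions: NaH (1.1 equiv), THF, 0 °C → rt
Reagents that add atoms: none
Why: Horner–Wadsworth–Emmons olefination with the stabilised phosphonoacetamide anion gives the E-configured cinnamic N-methoxy-N-methylamide directly from the aromatic aldehyde.

Step 8
Reactants: 9 3-[6-(1,3-dioxolan-2-yl)-2,3-dimethoxyphenyl]-4-methoxy-6-methyl-2H-pyran-2-one; 13 (2E)-3-[4-(benzyloxy)-3,5-dimethoxyphenyl]-N-methoxy-N-methylprop-2-enamide
Product: 14 6-{(3E)-4-[4-(benzyloxy)-3,5-dimethoxyphenyl]-2-oxobut-3-en-1-yl}-3-[6-(1,3-dioxolan-2-yl)-2,3-dimethoxyphenyl]-4-methoxy-2H-pyran-2-one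
Conditions: 9, LiN(iPr)2 (1.05 equiv), THF, −78 °C; then 13, −78 → −30 °C; AcOH quench
Reagents that add atoms: none
Why: Amide bases deprotonate the 6-methyl group of 4-methoxy-6-methyl-2-pyrones to a vinylogous ester enolate that reacts at its exocyclic carbon, and 1,2-addition to the unsaturated N-methoxy-N-methylamide gives a chelated adduct that releases the acidic cinnamoylmethyl ketone only on quench (Weinreb ketone synthesis, forming C4a''–C4'').

Step 9
Reactants: 14 6-{(3E)-4-[4-(benzyloxy)-3,5-dimethoxyphenyl]-2-oxobut-3-en-1-yl}-3-[6-(1,3-dioxolan-2-yl)-2,3-dimethoxyphenyl]-4-methoxy-2H-pyran-2-one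
Product: 16 (2E)-3-[4-(benzyloxy)-3,5-dimethoxyphenyl]-1-{3-[6-(1,3-dioxolan-2-yl)-2,3-dimethoxyphenyl]-2,6-dihydroxy-4-methoxyphenyl}prop-2-en-1-one, via ring-opened methyl ester 15 (not isolated)
Conditions: Mg(OMe)2 (4 equiv), MeOH–THF, 60 °C; AcOH to pH 6–7, 0 °C; crude product used at once
Reagents that add atoms: none
Why: Methoxide attacks the lactone carbonyl C8a'' and opens the pyrone to ester 15, a cis-β-methoxyacrylate whose 5,7-diketone sits in a magnesium chelate; the central carbon C4a'' of that diketone then acylates itself on the ester carbonyl (Claisen condensation), methoxide leaves, and two enolisations give aromatic ring D. The closest known reaction is the Mg(OMe)2-mediated conversion of 6-(2-oxoalkyl)-2-pyrones into acylphloroglucinols used in biomimetic polyketide cyclisations. Ring D closes by 6-exo-trig acyl substitution, the pyrone ring is consumed, and no stereocentre is formed. The step needs Claisen folding to beat aldol folding, relactonisation and methoxide addition to the enone: C8'' is a fully substituted enol-ether carbon that cannot act as an aldol donor, the cis geometry inherited from the pyrone keeps ester and diketone within reach, methoxide addition to the enone is reversible, and only the Claisen path ends in an aromatic magnesium bis-phenoxide that drains the equilibria. The strongly basic medium should hold the product as the open chalcone phenoxide, and a cold near-neutral quench with immediate benzylation limits closure to racemic flavanone and spares the dioxolane.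

Step 10
Reactants: 16 (2E)-3-[4-(benzyloxy)-3,5-dimethoxyphenyl]-1-{3-[6-(1,3-dioxolan-2-yl)-2,3-dimethoxyphenyl]-2,6-dihydroxy-4-methoxyphenyl}prop-2-en-1-one
Product: 17 (2E)-1-{6-(benzyloxy)-3-[6-(1,3-dioxolan-2-yl)-2,3-dimethoxyphenyl]-2-hydroxy-4-methoxyphenyl}-3-[4-(benzyloxy)-3,5-dimethoxyphenyl]prop-2-en-1-one
Conditions: BnBr (1.05 equiv), K2CO3 (1.5 equiv), acetone, rt
Reagents that add atoms: benzyl bromide, BrCc1ccccc1
Why: Williamson mono-alkylation of a 2,6-dihydroxyaryl ketone stops after one ether because the second hydroxyl stays chelated, and it should take the C5'' oxygen because the C8a'' oxygen is shielded by the perpendicular, doubly ortho-substituted ring B, which leaves free exactly the oxygen that becomes O1''.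

Step 11
Reactants: 17 (2E)-1-{6-(benzyloxy)-3-[6-(1,3-dioxolan-2-yl)-2,3-dimethoxyphenyl]-2-hydroxy-4-methoxyphenyl}-3-[4-(benzyloxy)-3,5-dimethoxyphenyl]prop-2-en-1-one
Product: 18 (2S)-5-(benzyloxy)-2-[4-(benzyloxy)-3,5-dimethoxyphenyl]-8-[6-(1,3-dioxolan-2-yl)-2,3-dimethoxyphenyl]-7-methoxy-2,3-dihydro-4H-chromen-4-one
Conditions: catalyst Q (20 mol %), toluene, 0 °C → rt
Reagents that add atoms: none
Why: In this organocatalytic intramolecular oxa-Michael addition of a 2'-hydroxychalcone (6-endo-trig), the quinuclidine nitrogen activates the C8a'' phenol while the thiourea binds the enone carbonyl, so the catalyst chooses the face of C2'' and sets it as S, and the 6'-benzyloxy group makes closure to the flavanone effectively irreversible under these weakly basic conditions.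

Step 12
Reactants: 18 (2S)-5-(benzyloxy)-2-[4-(benzyloxy)-3,5-dimethoxyphenyl]-8-[6-(1,3-dioxolan-2-yl)-2,3-dimethoxyphenyl]-7-methoxy-2,3-dihydro-4H-chromen-4-one
Product: 19 2-{(2S)-5-(benzyloxy)-2-[4-(benzyloxy)-3,5-dimethoxyphenyl]-7-methoxy-4-oxo-3,4-dihydro-2H-chromen-8-yl}-3,4-dimethoxybenzaldehyde
Conditions: 1 M HCl, THF, rt
Reagents that add atoms: water, O
Why: Acid-catalysed acetal hydrolysis of the electron-rich aryl dioxolane runs in dilute acid at room temperature, where the flavanone and the benzyl ethers are stable and, with O1'' now inside ring F, the freed aldehyde has no phenol with which to form a lactol.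

Step 13
Reactants: 20 1-(2,6-dihydroxy-4-methoxyphenyl)ethan-1-one
Product: 21 1-[2-(benzyloxy)-6-hydroxy-4-methoxyphenyl]ethan-1-one
Conditions: BnBr (1.0 equiv), K2CO3, acetone, reflux
Reagents that add atoms: benzyl bromide, BrCc1ccccc1
Why: Williamson mono-benzylation of the symmetric 2,6-dihydroxyacetophenone stops cleanly because the remaining hydroxyl is held in a hydrogen bond to the ketone.

Step 14
Reactants: 21 1-[2-(benzyloxy)-6-hydroxy-4-methoxyphenyl]ethan-1-one
Product: 22 tert-butyl 3-[2-(benzyloxy)-6-hydroxy-4-methoxyphenyl]-3-oxopropanoate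
Conditions: LiN(SiMe3)2 (3.3 equiv), THF, −78 → −20 °C; Boc2O (1.2 equiv), −78 → 0 °C; AcOH quench
Reagents that add atoms: di-tert-butyl dicarbonate, CC(C)(C)OC(=O)OC(=O)OC(C)(C)C
Why: Claisen-type C-acylation of the ketone enolate by the dicarbonate, reached either directly or through the aryl carbonate by a Baker–Venkataraman-type O-to-C acyl shift, gives the tert-butyl β-keto ester, which the excess base protects as its enolate.

Step 15
Reactants: 19 2-{(2S)-5-(benzyloxy)-2-[4-(benzyloxy)-3,5-dimethoxyphenyl]-7-methoxy-4-oxo-3,4-dihydro-2H-chromen-8-yl}-3,4-dimethoxybenzaldehyde; 22 tert-butyl 3-[2-(benzyloxy)-6-hydroxy-4-methoxyphenyl]-3-oxopropanoate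
Product: 23 tert-butyl 2-[2-(benzyloxy)-6-hydroxy-4-methoxybenzoyl]-3-(2-{(2S)-5-(benzyloxy)-2-[4-(benzyloxy)-3,5-dimethoxyphenyl]-7-methoxy-4-oxo-3,4-dihydro-2H-chromen-8-yl}-3,4-dimethoxyphenyl)prop-2-enoate (E/Z mixture)
Conditions: piperidine (20 mol %), AcOH (20 mol %), 4 Å molecular sieves, toluene, rt
Reagents that add atoms: none
Why: Knoevenagel condensation under piperidinium acetate catalysis forms the C2–C3 bond under conditions too weakly basic to open ring F, and the bulky tert-butyl ester slows uncatalysed closure of the alkylidene.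

Step 16
Reactants: 23 tert-butyl 2-[2-(benzyloxy)-6-hydroxy-4-methoxybenzoyl]-3-(2-{(2S)-5-(benzyloxy)-2-[4-(benzyloxy)-3,5-dimethoxyphenyl]-7-methoxy-4-oxo-3,4-dihydro-2H-chromen-8-yl}-3,4-dimethoxyphenyl)prop-2-enoate
Product: 25 (2S)-5-(benzyloxy)-2-(2-{(2S)-5-(benzyloxy)-2-[4-(benzyloxy)-3,5-dimethoxyphenyl]-7-methoxy-4-oxo-3,4-dihydro-2H-chromen-8-yl}-3,4-dimethoxyphenyl)-7-methoxy-2,3-dihydro-4H-chromen-4-one, via tert-butyl flavanone-3-carboxylate 24 (not isolated)
Conditions: catalyst Q (10 mol %), toluene, −25 °C; then TsOH·H2O (1 equiv), 80 °C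
Reagents that add atoms: none
Why: In this thiourea-catalysed asymmetric oxa-Michael addition to an alkylidene β-keto ester (6-endo-trig), the thiourea binds the dicarbonyl and the quinuclidine delivers the ring A phenol to one face of C2, so the catalyst sets C2 as S from either alkene isomer, and acid then removes the tert-butyl ester by decarboxylation without enolising towards C2.

Step 17
Reactants: 25 (2S)-5-(benzyloxy)-2-(2-{(2S)-5-(benzyloxy)-2-[4-(benzyloxy)-3,5-dimethoxyphenyl]-7-methoxy-4-oxo-3,4-dihydro-2H-chromen-8-yl}-3,4-dimethoxyphenyl)-7-methoxy-2,3-dihydro-4H-chromen-4-one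
Product: 26 (2S)-5-hydroxy-2-{2-[(2S)-5-hydroxy-2-(4-hydroxy-3,5-dimethoxyphenyl)-7-methoxy-4-oxo-3,4-dihydro-2H-chromen-8-yl]-3,4-dimethoxyphenyl}-7-methoxy-2,3-dihydro-4H-chromen-4-one (CNP0229789.1)
Conditions: H2 (1 atm), Pd/C (10 wt %), EtOAc–MeOH, rt, stopped after uptake of three equivalents
Reagents that add atoms: none
Why: Catalytic hydrogenolysis cleaves the three aryl benzyl ethers under neutral conditions that leave the flavanone carbonyls, the benzylic C2–O1 bonds and both stereocentres untouched when hydrogen uptake is monitored.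

**Compound list**

1 | 2-bromo-3,4-dimethoxybenzaldehyde | COc1ccc(C=O)c(Br)c1OC | starting material
2 | 2-(2-bromo-3,4-dimethoxyphenyl)-1,3-dioxolane | COc1ccc(C2OCCO2)c(Br)c1OC | intermediate
3 | ethyl bromoacetate | CCOC(=O)CBr | starting material
4 | (2-ethoxy-2-oxoethyl)zinc bromide (Reformatsky reagent) | CCOC(=O)C[Zn]Br | intermediate
5 | ethyl 2-[6-(1,3-dioxolan-2-yl)-2,3-dimethoxyphenyl]acetate | CCOC(=O)Cc1c(C2OCCO2)ccc(OC)c1OC | intermediate
6 | ethyl 2-[6-(1,3-dioxolan-2-yl)-2,3-dimethoxyphenyl]-3-oxobutanoate | CCOC(=O)C(C(C)=O)c1c(C2OCCO2)ccc(OC)c1OC | intermediate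
7 | ethyl 2-[6-(1,3-dioxolan-2-yl)-2,3-dimethoxyphenyl]-3,5-dioxohexanoate | CCOC(=O)C(C(=O)CC(C)=O)c1c(C2OCCO2)ccc(OC)c1OC | intermediate
8 | 3-[6-(1,3-dioxolan-2-yl)-2,3-dimethoxyphenyl]-4-hydroxy-6-methyl-2H-pyran-2-one | Cc1cc(O)c(-c2c(C3OCCO3)ccc(OC)c2OC)c(=O)o1 | intermediate
9 | 3-[6-(1,3-dioxolan-2-yl)-2,3-dimethoxyphenyl]-4-methoxy-6-methyl-2H-pyran-2-one | COc1cc(C)oc(=O)c1-c1c(C2OCCO2)ccc(OC)c1OC | intermediate
10 | syringaldehyde (4-hydroxy-3,5-dimethoxybenzaldehyde) | COc1cc(C=O)cc(OC)c1O | starting material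
11 | 4-(benzyloxy)-3,5-dimethoxybenzaldehyde | COc1cc(C=O)cc(OC)c1OCc1ccccc1 | intermediate
12 | diethyl {2-[methoxy(methyl)amino]-2-oxoethyl}phosphonate | CCOP(=O)(CC(=O)N(C)OC)OCC | starting material
13 | (2E)-3-[4-(benzyloxy)-3,5-dimethoxyphenyl]-N-methoxy-N-methylprop-2-enamide | CON(C)C(=O)/C=C/c1cc(OC)c(OCc2ccccc2)c(OC)c1 | intermediate
14 | 6-{(3E)-4-[4-(benzyloxy)-3,5-dimethoxyphenyl]-2-oxobut-3-en-1-yl}-3-[6-(1,3-dioxolan-2-yl)-2,3-dimethoxyphenyl]-4-methoxy-2H-pyran-2-one (key-step precursor) | COc1cc(CC(=O)/C=C/c2cc(OC)c(OCc3ccccc3)c(OC)c2)oc(=O)c1-c1c(C2OCCO2)ccc(OC)c1OC | intermediate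
15 | methyl (2E,8E)-9-[4-(benzyloxy)-3,5-dimethoxyphenyl]-2-[6-(1,3-dioxolan-2-yl)-2,3-dimethoxyphenyl]-3-methoxy-5,7-dioxonona-2,8-dienoate | COC(=O)/C(=C(/OC)CC(=O)CC(=O)/C=C/c1cc(OC)c(OCc2ccccc2)c(OC)c1)c1c(C2OCCO2)ccc(OC)c1OC | intermediate
16 | (2E)-3-[4-(benzyloxy)-3,5-dimethoxyphenyl]-1-{3-[6-(1,3-dioxolan-2-yl)-2,3-dimethoxyphenyl]-2,6-dihydroxy-4-methoxyphenyl}prop-2-en-1-one (key-step product, ring D chalcone) | COc1cc(O)c(C(=O)/C=C/c2cc(OC)c(OCc3ccccc3)c(OC)c2)c(O)c1-c1c(C2OCCO2)ccc(OC)c1OC | intermediate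
17 | (2E)-1-{6-(benzyloxy)-3-[6-(1,3-dioxolan-2-yl)-2,3-dimethoxyphenyl]-2-hydroxy-4-methoxyphenyl}-3-[4-(benzyloxy)-3,5-dimethoxyphenyl]prop-2-en-1-one | COc1cc(OCc2ccccc2)c(C(=O)/C=C/c2cc(OC)c(OCc3ccccc3)c(OC)c2)c(O)c1-c1c(C2OCCO2)ccc(OC)c1OC | intermediate
18 | (2S)-5-(benzyloxy)-2-[4-(benzyloxy)-3,5-dimethoxyphenyl]-8-[6-(1,3-dioxolan-2-yl)-2,3-dimethoxyphenyl]-7-methoxy-2,3-dihydro-4H-chromen-4-one | COc1cc(OCc2ccccc2)c2c(c1-c1c(C3OCCO3)ccc(OC)c1OC)O[C@H](c1cc(OC)c(OCc3ccccc3)c(OC)c1)CC2=O | intermediate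
19 | 2-{(2S)-5-(benzyloxy)-2-[4-(benzyloxy)-3,5-dimethoxyphenyl]-7-methoxy-4-oxo-3,4-dihydro-2H-chromen-8-yl}-3,4-dimethoxybenzaldehyde | COc1cc(OCc2ccccc2)c2c(c1-c1c(C=O)ccc(OC)c1OC)O[C@H](c1cc(OC)c(OCc3ccccc3)c(OC)c1)CC2=O | intermediate
20 | 1-(2,6-dihydroxy-4-methoxyphenyl)ethan-1-one | COc1cc(O)c(C(C)=O)c(O)c1 | starting material
21 | 1-[2-(benzyloxy)-6-hydroxy-4-methoxyphenyl]ethan-1-one | COc1cc(O)c(C(C)=O)c(OCc2ccccc2)c1 | intermediate
22 | tert-butyl 3-[2-(benzyloxy)-6-hydroxy-4-methoxyphenyl]-3-oxopropanoate | COc1cc(O)c(C(=O)CC(=O)OC(C)(C)C)c(OCc2ccccc2)c1 | intermediate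
23 | tert-butyl 2-[2-(benzyloxy)-6-hydroxy-4-methoxybenzoyl]-3-(2-{(2S)-5-(benzyloxy)-2-[4-(benzyloxy)-3,5-dimethoxyphenyl]-7-methoxy-4-oxo-3,4-dihydro-2H-chromen-8-yl}-3,4-dimethoxyphenyl)prop-2-enoate (E/Z mixture) | COc1cc(O)c(C(=O)C(C(=O)OC(C)(C)C)=Cc2ccc(OC)c(OC)c2-c2c(OC)cc(OCc3ccccc3)c3c2O[C@H](c2cc(OC)c(OCc4ccccc4)c(OC)c2)CC3=O)c(OCc2ccccc2)c1 | intermediate
24 | tert-butyl (2S)-5-(benzyloxy)-2-(2-{(2S)-5-(benzyloxy)-2-[4-(benzyloxy)-3,5-dimethoxyphenyl]-7-methoxy-4-oxo-3,4-dihydro-2H-chromen-8-yl}-3,4-dimethoxyphenyl)-7-methoxy-4-oxo-3,4-dihydro-2H-chromene-3-carboxylate (C3 epimers) | COc1cc(OCc2ccccc2)c2c(c1)O[C@H](c1ccc(OC)c(OC)c1-c1c(OC)cc(OCc3ccccc3)c3c1O[C@H](c1cc(OC)c(OCc4ccccc4)c(OC)c1)CC3=O)C(C(=O)OC(C)(C)C)C2=O | intermediate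
25 | (2S)-5-(benzyloxy)-2-(2-{(2S)-5-(benzyloxy)-2-[4-(benzyloxy)-3,5-dimethoxyphenyl]-7-methoxy-4-oxo-3,4-dihydro-2H-chromen-8-yl}-3,4-dimethoxyphenyl)-7-methoxy-2,3-dihydro-4H-chromen-4-one | COc1cc(OCc2ccccc2)c2c(c1)O[C@H](c1ccc(OC)c(OC)c1-c1c(OC)cc(OCc3ccccc3)c3c1O[C@H](c1cc(OC)c(OCc4ccccc4)c(OC)c1)CC3=O)CC2=O | intermediate
26 | (2S)-5-hydroxy-2-{2-[(2S)-5-hydroxy-2-(4-hydroxy-3,5-dimethoxyphenyl)-7-methoxy-4-oxo-3,4-dihydro-2H-chromen-8-yl]-3,4-dimethoxyphenyl}-7-methoxy-2,3-dihydro-4H-chromen-4-one (CNP0229789.1) | COc1cc(O)c2c(c1)O[C@H](c1ccc(OC)c(OC)c1-c1c(OC)cc(O)c3c1O[C@H](c1cc(OC)c(O)c(OC)c1)CC3=O)CC2=O | target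

**Step count and risks**

Total step count: 17. Longest linear sequence: 13 steps (steps 1–5, 8–12, 15–17, from compound 1).

The three steps most likely to fail:

Step 9 (key step). The anionic pyrone may resist unzipping, methoxide may add to the enone, or the liberated 2',6'-dihydroxychalcone may close to racemic flavanones through either hydroxyl before it is benzylated. The fallback folds the chain before the enone exists. Setting out from 9, the lithiated pyrone is acylated with N-methoxy-N-methylacetamide (conditions of step 8) to the 6-(2-oxopropyl)pyrone F1. Mg(OMe)2 in MeOH then folds this saturated chain, which carries no Michael acceptor, to the ring D acetophenone F2; this is the direct counterpart of the long-known acetonylpyrone to phloroacetophenone conversion. Mono-benzylation as in step 10 gives the C5''-O-benzyl acetophenone F3, and Claisen–Schmidt condensation of F3 with aldehyde 11 (KOH, EtOH, rt) returns to the route at 17.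

Step 11. Facial discrimination and turnover may be poor at a phenol that is chelated and flanked by ring B, and slow retro-oxa-Michael reaction may erode the enantiomeric purity. The fallback resolves the centre instead of inducing it. Setting out from 17, NaOAc in refluxing EtOH closes ring F without control to the racemic flavanone F4. Asymmetric transfer hydrogenation with RuCl[(R,R)-TsDPEN](p-cymene) and HCO2H–Et3N, a known kinetic resolution of racemic flavanones, is expected to reduce the (2''R) enantiomer to the cis-(2R,4R)-flavan-4-ol F5 and leave the (2''S) ketone. That ketone is separated by chromatography and is compound 18, where the route resumes.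

Step 15. The condensation may stall at the aldehyde, which sits ortho to the biaryl bond, and long contact with amine may close the alkylidene without control or epimerise C2''. The fallback gives up the ester activation. Setting out from 19, the dilithium dianion of 21 (LiN(SiMe3)2, 2.1 equiv, THF, −78 °C) adds to the aldehyde to give the β-hydroxy ketone F6; this is a directed aldol addition, quenched cold with AcOH so that ring F is not enolised. PPTS in toluene at 60 °C dehydrates the aldol to the unit 1 chalcone F7. Catalyst Q then closes ring C under the conditions of step 11, and the product is compound 25, where the route resumes.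

Further compounds
F1 | step 9 | 3-[6-(1,3-dioxolan-2-yl)-2,3-dimethoxyphenyl]-4-methoxy-6-(2-oxopropyl)-2H-pyran-2-one | CC(=O)Cc1cc(OC)c(-c2c(C3OCCO3)ccc(OC)c2OC)c(=O)o1
F2 | step 9 | 1-{3-[6-(1,3-dioxolan-2-yl)-2,3-dimethoxyphenyl]-2,6-dihydroxy-4-methoxyphenyl}ethan-1-one | COc1cc(O)c(C(C)=O)c(O)c1-c1c(C2OCCO2)ccc(OC)c1OC
F3 | step 9 | 1-{6-(benzyloxy)-3-[6-(1,3-dioxolan-2-yl)-2,3-dimethoxyphenyl]-2-hydroxy-4-methoxyphenyl}ethan-1-one | COc1cc(OCc2ccccc2)c(C(C)=O)c(O)c1-c1c(C2OCCO2)ccc(OC)c1OC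
F4 | step 11 | racemic 5-(benzyloxy)-2-[4-(benzyloxy)-3,5-dimethoxyphenyl]-8-[6-(1,3-dioxolan-2-yl)-2,3-dimethoxyphenyl]-7-methoxy-2,3-dihydro-4H-chromen-4-one | COc1cc(OCc2ccccc2)c2c(c1-c1c(C3OCCO3)ccc(OC)c1OC)OC(c1cc(OC)c(OCc3ccccc3)c(OC)c1)CC2=O
F5 | step 11 | (2R,4R)-5-(benzyloxy)-2-[4-(benzyloxy)-3,5-dimethoxyphenyl]-8-[6-(1,3-dioxolan-2-yl)-2,3-dimethoxyphenyl]-7-methoxy-3,4-dihydro-2H-chromen-4-ol | COc1cc(OCc2ccccc2)c2c(c1-c1c(C3OCCO3)ccc(OC)c1OC)O[C@@H](c1cc(OC)c(OCc3ccccc3)c(OC)c1)C[C@H]2O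
F6 | step 15 | 1-[2-(benzyloxy)-6-hydroxy-4-methoxyphenyl]-3-(2-{(2S)-5-(benzyloxy)-2-[4-(benzyloxy)-3,5-dimethoxyphenyl]-7-methoxy-4-oxo-3,4-dihydro-2H-chromen-8-yl}-3,4-dimethoxyphenyl)-3-hydroxypropan-1-one (carbinol epimers) | COc1cc(O)c(C(=O)CC(O)c2ccc(OC)c(OC)c2-c2c(OC)cc(OCc3ccccc3)c3c2O[C@H](c2cc(OC)c(OCc4ccccc4)c(OC)c2)CC3=O)c(OCc2ccccc2)c1
F7 | step 15 | (2E)-1-[2-(benzyloxy)-6-hydroxy-4-methoxyphenyl]-3-(2-{(2S)-5-(benzyloxy)-2-[4-(benzyloxy)-3,5-dimethoxyphenyl]-7-methoxy-4-oxo-3,4-dihydro-2H-chromen-8-yl}-3,4-dimethoxyphenyl)prop-2-en-1-one | COc1cc(O)c(C(=O)/C=C/c2ccc(OC)c(OC)c2-c2c(OC)cc(OCc3ccccc3)c3c2O[C@H](c2cc(OC)c(OCc4ccccc4)c(OC)c2)CC3=O)c(OCc2ccccc2)c1
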